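**Assumption:** the target has no stereogenic element (no stereocentre, and each biaryl axis carries a symmetrical 2,4,6-trihydroxyphenyl ring), so "single enantiomer" is taken to mean the one achiral constitution shown. Rings are lettered A (3,5-dihydroxyphenyl), B (central ring), C (ring bonded to B through oxygen), D and E (the biphenyl, E terminal).

## Retrosynthetic overview

1. Target 17 comes from octadecamethyl ether 16 by global O-demethylation; all eight benzene rings are bought, none is built.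
2. The ring A–O–ring B bond is made by a redox-neutral copper-catalysed O-arylation of quinone 13 (ring B at the quinone level) with boronic acid 14, which also leaves the free OH of ring B.
3. The two ring B–O–ring C bonds are made by double addition–elimination of phenol 10 on 2,6-dichloro-1,4-benzoquinone 11.
4. The ring C–O–ring D bond is made by Ullmann coupling of biphenylol 6 with bromoaldehyde 7; a Dakin oxidation then unmasks the ring C phenol.
5. The ring D–ring E biaryl comes from oxidative homocoupling of two molecules of lithiated 1,3,5-trimethoxybenzene, then lithiation/borylation/oxidation. Assembly order: E–D, then C, then B, then A.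

## Route

Step 1
Reactants: 1 1,3,5-trimethoxybenzene (2 equiv)
Product: 3 2,2',4,4',6,6'-hexamethoxybiphenyl, via 2,4,6-trimethoxyphenyllithium 2 (not isolated)
Conditions: n-BuLi (1.05 equiv per 1), TMEDA, THF, 0 °C to rt; then anhydrous FeCl3 (1.1 equiv per 1), −78 °C to rt
Reagents that add atoms: none
Why: Directed ortho-metalation between two methoxy groups, then oxidative homocoupling in which FeCl3 joins two molecules of aryllithium 2 at their lithiated carbons, so two molecules of 1 give one molecule of 3; the coupling tolerates four ortho-methoxy groups, and no stereogenic axis arises because both rings are symmetrical.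

Step 2
Reactants: 3 2,2',4,4',6,6'-hexamethoxybiphenyl
Product: 6 2,2',4,4',6,6'-hexamethoxybiphenyl-3-ol, via 3-lithio-2,2',4,4',6,6'-hexamethoxybiphenyl 4 (not isolated), via lithium aryltrimethoxyborate 5 (not isolated)
Conditions: n-BuLi (1.0 equiv), TMEDA, THF, 0 °C; B(OMe)3, −78 °C to rt; then AcOH, 30% H2O2, 0 °C to rt
Reagents that add atoms: hydrogen peroxide, OO
Why: Directed ortho-metalation at one of four equivalent C–H positions flanked by two methoxy groups, borylation and boronate oxidation (aryl shift from boron to oxygen); one equivalent of base keeps it to mono-functionalisation, and unreacted 3 and the diol are separated by base extraction.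

Step 3
Reactants: 6 2,2',4,4',6,6'-hexamethoxybiphenyl-3-ol; 7 4-bromo-2,6-dimethoxybenzaldehyde
Product: 8 4-[(2,2',4,4',6,6'-hexamethoxybiphenyl-3-yl)oxy]-2,6-dimethoxybenzaldehyde
Conditions: CuI (10 mol %), picolinic acid (20 mol %), K3PO4 (2 equiv), DMSO, 90 °C, argon
Reagents that add atoms: none
Why: Ullmann-type copper-catalysed diaryl ether synthesis; the hindered 2,6-dimethoxyphenol is the nucleophile and the bromide has no ortho substituent and is activated by the para formyl group.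

Step 4
Reactants: 8 4-[(2,2',4,4',6,6'-hexamethoxybiphenyl-3-yl)oxy]-2,6-dimethoxybenzaldehyde
Product: 10 4-[(2,2',4,4',6,6'-hexamethoxybiphenyl-3-yl)oxy]-2,6-dimethoxyphenol, via aryl formate 9 (not isolated)
Conditions: 30% H2O2 (1.3 equiv), cat. H2SO4, MeOH, rt
Reagents that add atoms: hydrogen peroxide, OO
Why: Acid-catalysed Dakin oxidation; the electron-rich 2,6-dimethoxy-4-aryloxyphenyl group migrates to oxygen and the formate is methanolysed in the same pot, giving the hindered ring C phenol.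

Step 5
Reactants: 10 4-[(2,2',4,4',6,6'-hexamethoxybiphenyl-3-yl)oxy]-2,6-dimethoxyphenol (2.1 equiv); 11 2,6-dichloro-1,4-benzoquinone
Product: 13 2,6-bis{4-[(2,2',4,4',6,6'-hexamethoxybiphenyl-3-yl)oxy]-2,6-dimethoxyphenoxy}-1,4-benzoquinone, via 2-aryloxy-6-chloro-1,4-benzoquinone 12 (not isolated)
Conditions: Cs2CO3 (2.2 equiv), MeCN, 0 °C to rt, argon, dark, slow addition of the phenoxide
Reagents that add atoms: none
Why: Two-fold addition–elimination (vinylogous acyl substitution) of a phenoxide on a 2,6-dihaloquinone; each C–Cl carbon is the beta carbon of an enone, so even a di-ortho-substituted phenoxide reacts without a metal.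

Step 6
Reactants: 13 2,6-bis{4-[(2,2',4,4',6,6'-hexamethoxybiphenyl-3-yl)oxy]-2,6-dimethoxyphenoxy}-1,4-benzoquinone; 14 3,5-dimethoxyphenylboronic acid (2 equiv)
Product: 16 4-(3,5-dimethoxyphenoxy)-3,5-bis{4-[(2,2',4,4',6,6'-hexamethoxybiphenyl-3-yl)oxy]-2,6-dimethoxyphenoxy}phenol, via aryl borate ester 15 (not isolated)
Conditions: CuOAc (10 mol %), 4 Å molecular sieves, ClCH2CH2Cl, 40 °C, argon (no O2); then aq. NH4Cl
Reagents that add atoms: none
Why: Proposed new method: copper-catalysed redox-neutral O-arylation of a 1,4-benzoquinone by an arylboronic acid, in which the quinone itself is the two-electron oxidant that a Chan–Lam coupling normally draws from O2; monovalent copper is oxidised by 13 to a divalent copper semiquinonate held at O-1 by the chelating pocket of the two flanking aryl-ether oxygens and their ortho-methoxy groups, while the hard boron acid sits on the more basic, unhindered vinylogous-carbonate oxygen O-4; acetate-assisted boron-to-copper transmetalation gives an aryl divalent copper semiquinonate whose valence tautomer, an aryl trivalent copper aryloxide, forms the C–O bond at O-1 by reductive elimination and returns monovalent copper; O-4 leaves as borate 15 and becomes the free ring B phenol on work-up; the reaction stops there because the quinone is the only oxidant present, and C-arylation at C-3/C-5 is disfavoured because these are the electron-rich ends of the aryloxy enol ethers; closest known reaction type: Chan–Lam O-arylation of phenols with arylboronic acids.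

Step 7
Reactants: 16 4-(3,5-dimethoxyphenoxy)-3,5-bis{4-[(2,2',4,4',6,6'-hexamethoxybiphenyl-3-yl)oxy]-2,6-dimethoxyphenoxy}phenol
Product: 17 4-(3,5-dihydroxyphenoxy)-3,5-bis{4-[(2,2',4,4',6,6'-hexahydroxybiphenyl-3-yl)oxy]-2,6-dihydroxyphenoxy}phenol (CNP0227063.0)
Conditions: BBr3 (60 equiv), CH2Cl2, −78 °C to rt, argon; MeOH then H2O at 0 °C; Sephadex LH-20 (degassed MeOH)
Reagents that add atoms: none
Why: Lewis-acid cleavage of all eighteen aryl methyl ethers (bromide attacks the O-methyl carbon of the boron-complexed ether); diaryl ether and biaryl bonds are inert to BBr3, and no stereocentre exists to be disturbed.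

## Compound list

1 | 1,3,5-trimethoxybenzene | COc1cc(OC)cc(OC)c1 | starting material
2 | 2,4,6-trimethoxyphenyllithium | [Li]c1c(OC)cc(OC)cc1OC | intermediate (not isolated)
3 | 2,2',4,4',6,6'-hexamethoxybiphenyl | COc1cc(OC)c(-c2c(OC)cc(OC)cc2OC)c(OC)c1 | intermediate
4 | 3-lithio-2,2',4,4',6,6'-hexamethoxybiphenyl | [Li]c1c(OC)cc(OC)c(-c2c(OC)cc(OC)cc2OC)c1OC | intermediate (not isolated)
5 | lithium trimethoxy(2,2',4,4',6,6'-hexamethoxybiphenyl-3-yl)borate | [Li+].CO[B-](OC)(OC)c1c(OC)cc(OC)c(-c2c(OC)cc(OC)cc2OC)c1OC | intermediate (not isolated)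
6 | 2,2',4,4',6,6'-hexamethoxybiphenyl-3-ol | Oc1c(OC)cc(OC)c(-c2c(OC)cc(OC)cc2OC)c1OC | intermediate
7 | 4-bromo-2,6-dimethoxybenzaldehyde | O=Cc1c(OC)cc(Br)cc1OC | starting material
8 | 4-[(2,2',4,4',6,6'-hexamethoxybiphenyl-3-yl)oxy]-2,6-dimethoxybenzaldehyde | O=Cc1c(OC)cc(Oc2c(OC)cc(OC)c(-c3c(OC)cc(OC)cc3OC)c2OC)cc1OC | intermediate
9 | 4-[(2,2',4,4',6,6'-hexamethoxybiphenyl-3-yl)oxy]-2,6-dimethoxyphenyl formate | O=COc1c(OC)cc(Oc2c(OC)cc(OC)c(-c3c(OC)cc(OC)cc3OC)c2OC)cc1OC | intermediate (not isolated)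
10 | 4-[(2,2',4,4',6,6'-hexamethoxybiphenyl-3-yl)oxy]-2,6-dimethoxyphenol | Oc1c(OC)cc(Oc2c(OC)cc(OC)c(-c3c(OC)cc(OC)cc3OC)c2OC)cc1OC | intermediate
11 | 2,6-dichloro-1,4-benzoquinone | O=C1C=C(Cl)C(=O)C(Cl)=C1 | starting material
12 | 2-chloro-6-{4-[(2,2',4,4',6,6'-hexamethoxybiphenyl-3-yl)oxy]-2,6-dimethoxyphenoxy}-1,4-benzoquinone | O=C1C=C(Cl)C(=O)C(Oc2c(OC)cc(Oc3c(OC)cc(OC)c(-c4c(OC)cc(OC)cc4OC)c3OC)cc2OC)=C1 | intermediate (not isolated)
13 | 2,6-bis{4-[(2,2',4,4',6,6'-hexamethoxybiphenyl-3-yl)oxy]-2,6-dimethoxyphenoxy}-1,4-benzoquinone | O=C1C=C(Oc2c(OC)cc(Oc3c(OC)cc(OC)c(-c4c(OC)cc(OC)cc4OC)c3OC)cc2OC)C(=O)C(Oc2c(OC)cc(Oc3c(OC)cc(OC)c(-c4c(OC)cc(OC)cc4OC)c3OC)cc2OC)=C1 | intermediate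
14 | 3,5-dimethoxyphenylboronic acid | COc1cc(OC)cc(B(O)O)c1 | starting material
15 | dihydroxyboryl ester (aryl borate) of phenol 16 | OB(O)Oc1cc(Oc2c(OC)cc(Oc3c(OC)cc(OC)c(-c4c(OC)cc(OC)cc4OC)c3OC)cc2OC)c(Oc2cc(OC)cc(OC)c2)c(Oc2c(OC)cc(Oc3c(OC)cc(OC)c(-c4c(OC)cc(OC)cc4OC)c3OC)cc2OC)c1 | intermediate (not isolated)
16 | 4-(3,5-dimethoxyphenoxy)-3,5-bis{4-[(2,2',4,4',6,6'-hexamethoxybiphenyl-3-yl)oxy]-2,6-dimethoxyphenoxy}phenol | Oc1cc(Oc2c(OC)cc(Oc3c(OC)cc(OC)c(-c4c(OC)cc(OC)cc4OC)c3OC)cc2OC)c(Oc2cc(OC)cc(OC)c2)c(Oc2c(OC)cc(Oc3c(OC)cc(OC)c(-c4c(OC)cc(OC)cc4OC)c3OC)cc2OC)c1 | intermediate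
17 | 4-(3,5-dihydroxyphenoxy)-3,5-bis{4-[(2,2',4,4',6,6'-hexahydroxybiphenyl-3-yl)oxy]-2,6-dihydroxyphenoxy}phenol (CNP0227063.0) | Oc1cc(O)cc(Oc2c(Oc3c(O)cc(Oc4c(O)cc(O)c(-c5c(O)cc(O)cc5O)c4O)cc3O)cc(O)cc2Oc2c(O)cc(Oc3c(O)cc(O)c(-c4c(O)cc(O)cc4O)c3O)cc2O)c1 | target

## Step count and risks

Total step count: 7. Longest linear sequence: 7 steps (1 → 3 → 6 → 8 → 10 → 13 → 16 → 17); two molecules of 1 are joined in step 1 and phenol 10 is used twice in step 5.

**Step 5 (double substitution on the dichloroquinone).** The electron-rich phenoxide of 10 may reduce 11 by electron transfer instead of substituting it, or the reaction may stall at 12. The fallback sets out from 10 and moves the ring B couplings to copper catalysis on an arene. Purchased 2,6-dibromo-4-methoxyphenol is O-arylated with 14 (Cu(OAc)2, pyridine, air, 4 Å molecular sieves, CH2Cl2; Chan–Lam coupling) to give 1,3-dibromo-2-(3,5-dimethoxyphenoxy)-5-methoxybenzene F1. A two-fold Ullmann coupling of F1 with two equivalents of 10 (CuI, picolinic acid, K3PO4, DMSO, 110 °C) gives 5-methoxy-2-(3,5-dimethoxyphenoxy)-1,3-bis{4-[(2,2',4,4',6,6'-hexamethoxybiphenyl-3-yl)oxy]-2,6-dimethoxyphenoxy}benzene F2. BBr3 under the conditions of step 7 then cleaves all nineteen methyl ethers, and the route is rejoined at 17.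

**Step 6 (the proposed new O-arylation).** It may arylate O-4 instead of O-1, may only homocouple 14 while reducing 13 to the hydroquinone, or may not turn over. The fallback uses known chemistry, sets out from 13 and comes back at 16. Na2S2O4 (EtOAc/H2O) reduces 13 to 2,6-bis{4-[(2,2',4,4',6,6'-hexamethoxybiphenyl-3-yl)oxy]-2,6-dimethoxyphenoxy}benzene-1,4-diol F3. Benzyl bromide (1.0 equiv, K2CO3, acetone) alkylates the less hindered and more acidic O-4 hydroxyl to give 4-(benzyloxy)-2,6-bis{4-[(2,2',4,4',6,6'-hexamethoxybiphenyl-3-yl)oxy]-2,6-dimethoxyphenoxy}phenol F4. Ullmann coupling of the remaining hindered OH with 1-iodo-3,5-dimethoxybenzene (CuI, picolinic acid, K3PO4, DMSO, 90 °C) gives 5-(benzyloxy)-2-(3,5-dimethoxyphenoxy)-1,3-bis{4-[(2,2',4,4',6,6'-hexamethoxybiphenyl-3-yl)oxy]-2,6-dimethoxyphenoxy}benzene F5. Hydrogenolysis (H2, Pd/C, EtOAc) gives 16. Any hydroquinone formed as a by-product of step 6 can be fed into this sequence.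

**Step 7 (eighteen-fold demethylation).** Cleavage may be incomplete, or the free nonadecaphenol may oxidise in air or be lost on isolation. The fallback sets out from 16 and comes back at 17 by isolating the product as a stable ester. After the BBr3 reaction and methanol quench, the crude polyphenol is peracetylated (Ac2O, pyridine, DMAP) to the nonadecaacetate of 17 F6. F6 is purified on silica (under-demethylated material is removed at this stage) and deacetylated with HCl in MeOH (from AcCl) under argon to give 17.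

## Further compounds

F1 | step 5 | 1,3-dibromo-2-(3,5-dimethoxyphenoxy)-5-methoxybenzene | COc1cc(Br)c(Oc2cc(OC)cc(OC)c2)c(Br)c1
F2 | step 5 | 5-methoxy-2-(3,5-dimethoxyphenoxy)-1,3-bis{4-[(2,2',4,4',6,6'-hexamethoxybiphenyl-3-yl)oxy]-2,6-dimethoxyphenoxy}benzene | COc1cc(Oc2c(OC)cc(Oc3c(OC)cc(OC)c(-c4c(OC)cc(OC)cc4OC)c3OC)cc2OC)c(Oc2cc(OC)cc(OC)c2)c(Oc2c(OC)cc(Oc3c(OC)cc(OC)c(-c4c(OC)cc(OC)cc4OC)c3OC)cc2OC)c1
F3 | step 6 | 2,6-bis{4-[(2,2',4,4',6,6'-hexamethoxybiphenyl-3-yl)oxy]-2,6-dimethoxyphenoxy}benzene-1,4-diol | Oc1cc(Oc2c(OC)cc(Oc3c(OC)cc(OC)c(-c4c(OC)cc(OC)cc4OC)c3OC)cc2OC)c(O)c(Oc2c(OC)cc(Oc3c(OC)cc(OC)c(-c4c(OC)cc(OC)cc4OC)c3OC)cc2OC)c1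
F4 | step 6 | 4-(benzyloxy)-2,6-bis{4-[(2,2',4,4',6,6'-hexamethoxybiphenyl-3-yl)oxy]-2,6-dimethoxyphenoxy}phenol | C(Oc1cc(Oc2c(OC)cc(Oc3c(OC)cc(OC)c(-c4c(OC)cc(OC)cc4OC)c3OC)cc2OC)c(O)c(Oc2c(OC)cc(Oc3c(OC)cc(OC)c(-c4c(OC)cc(OC)cc4OC)c3OC)cc2OC)c1)c1ccccc1
F5 | step 6 | 5-(benzyloxy)-2-(3,5-dimethoxyphenoxy)-1,3-bis{4-[(2,2',4,4',6,6'-hexamethoxybiphenyl-3-yl)oxy]-2,6-dimethoxyphenoxy}benzene | C(Oc1cc(Oc2c(OC)cc(Oc3c(OC)cc(OC)c(-c4c(OC)cc(OC)cc4OC)c3OC)cc2OC)c(Oc2cc(OC)cc(OC)c2)c(Oc2c(OC)cc(Oc3c(OC)cc(OC)c(-c4c(OC)cc(OC)cc4OC)c3OC)cc2OC)c1)c1ccccc1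
F6 | step 7 | nonadecaacetate of 17 | CC(=O)Oc1cc(OC(C)=O)cc(Oc2c(Oc3c(OC(C)=O)cc(Oc4c(OC(C)=O)cc(OC(C)=O)c(-c5c(OC(C)=O)cc(OC(C)=O)cc5OC(C)=O)c4OC(C)=O)cc3OC(C)=O)cc(OC(C)=O)cc2Oc2c(OC(C)=O)cc(Oc3c(OC(C)=O)cc(OC(C)=O)c(-c4c(OC(C)=O)cc(OC(C)=O)cc4OC(C)=O)c3OC(C)=O)cc2OC(C)=O)c1
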